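Ring B is cut between C5 (C–OH) and C6 (C=O). A C–C bond carrying oxygen on both carbons is the retron of an acyloin coupling, so the four carbons C1–C4 (bearing the phenethyl chain, the biaryl link, the oxo group and the methyl group) become the chain of a hexanedioate. Sodium and Me3SiCl join the two ester carbons in one operation and close ring B as a 1,2-bis(silyloxy)cyclohexene; its stereocentres vanish on aromatization. The precursor is a diethyl adipate with C4–Me, a silyl ether on O3, the trimethoxy form of ring A at C2 and the phenethyl group at C1. O3 is silylated in the aldol that creates it, so the γ-hydroxy ester cannot lactonize onto the C6 ester.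

Key step: step 15

Remark: the target has no stereocentre (the biaryl axis is undefined), so every sp3 centre made on the way is carried as a racemic diastereomer mixture. Ar = 2-[2-(2-methoxyphenyl)ethyl]-3,4,6-trimethoxy-5-methylphenyl (ring A, protected). Ring B locants: C1 phenethyl, C2 biaryl link, C3 C=O, C4 C–Me, C5 C–OH, C6 C=O.

Step 1
Reactants: 1 2-methoxybenzyl chloride
Product: 2 (2-methoxybenzyl)triphenylphosphonium chloride
Conditions: PPh3, toluene, reflux
Reagents that add atoms: triphenylphosphine, c1ccc(cc1)P(c1ccccc1)c1ccccc1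
Why: SN2 quaternization of the benzylic chloride by the phosphine should give the Wittig salt, which precipitates from toluene.

Step 2
Reactants: 2 (2-methoxybenzyl)triphenylphosphonium chloride; 3 3,5-dimethoxy-4-methylbenzaldehyde
Product: 5 1,3-dimethoxy-5-[2-(2-methoxyphenyl)ethenyl]-2-methylbenzene (E/Z mixture), via phosphonium ylide 4 (not isolated)
Conditions: KOt-Bu, THF, 0 °C to rt
Reagents that add atoms: none
Why: Wittig olefination of an unhindered benzaldehyde with a semi-stabilized ylide; the alkene geometry is irrelevant because the double bond is hydrogenated next.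

Step 3
Reactants: 5 1,3-dimethoxy-5-[2-(2-methoxyphenyl)ethenyl]-2-methylbenzene
Product: 6 1,3-dimethoxy-5-[2-(2-methoxyphenyl)ethyl]-2-methylbenzene
Conditions: H2 (1 atm), Pd/C, EtOAc, rt
Reagents that add atoms: none
Why: Catalytic hydrogenation of the stilbene double bond should leave the aryl methyl ethers untouched.

Step 4
Reactants: 6 1,3-dimethoxy-5-[2-(2-methoxyphenyl)ethyl]-2-methylbenzene
Product: 7 2-bromo-1-[2-(2-methoxyphenyl)ethyl]-3,5-dimethoxy-4-methylbenzene
Conditions: NBS (1.0 equiv), MeCN, 0 °C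
Reagents that add atoms: N-bromosuccinimide, O=C1CCC(=O)N1Br
Why: Electrophilic aromatic bromination should go to one of the two equivalent ring A positions that lie ortho to one methoxy group and para to the other, which are far more nucleophilic than any position of the anisole ring.

Step 5
Reactants: 7 2-bromo-1-[2-(2-methoxyphenyl)ethyl]-3,5-dimethoxy-4-methylbenzene
Product: 8 1-[2-(2-methoxyphenyl)ethyl]-2,3,5-trimethoxy-4-methylbenzene
Conditions: NaOMe, CuBr (10 mol %), EtOAc (cat.), MeOH/DMF, 110 °C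
Reagents that add atoms: sodium methoxide, [Na+].[O-]C
Why: Ullmann-type CuBr-catalysed methoxylation of an electron-rich aryl bromide, as used to make polymethoxytoluenes, should install the third ring A oxygen.

Step 6
Reactants: 8 1-[2-(2-methoxyphenyl)ethyl]-2,3,5-trimethoxy-4-methylbenzene
Product: 10 2-[2-(2-methoxyphenyl)ethyl]-3,4,6-trimethoxy-5-methylbenzaldehyde (Ar–CHO), via iminium salt 9 (not isolated)
Conditions: POCl3, DMF, 0 to 80 °C; then H2O, 0 °C
Reagents that add atoms: N,N-dimethylformamide, CN(C)C=O; water, O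
Why: Vilsmeier–Haack formylation should attack the only free ring A position, which is ortho and para to methoxy groups, while the singly activated anisole ring does not react with the chloroiminium ion.

Step 7
Reactants: 10 Ar–CHO; 11 triethyl phosphonoacetate
Product: 13 ethyl (E)-3-Ar-prop-2-enoate, via sodium phosphonate carbanion 12 (not isolated)
Conditions: NaH, THF, 0 °C to reflux
Reagents that add atoms: none
Why: Horner–Wadsworth–Emmons olefination tolerates di-ortho-substituted benzaldehydes and should give the E enoate.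

Step 8
Reactants: 13 ethyl (E)-3-Ar-prop-2-enoate
Product: 14 (E)-3-Ar-prop-2-en-1-ol
Conditions: i-Bu2AlH (2.3 equiv), CH2Cl2, −78 °C; aq. KNaC4H4O6 (potassium sodium tartrate)
Reagents that add atoms: none
Why: 1,2-Reduction of an enoate by i-Bu2AlH is the standard route to the allylic alcohol.

Step 9
Reactants: 14 (E)-3-Ar-prop-2-en-1-ol; 15 4-phenylbutanoyl chloride
Product: 16 (E)-3-Ar-prop-2-en-1-yl 4-phenylbutanoate
Conditions: Et3N, DMAP (cat.), CH2Cl2, 0 °C
Reagents that add atoms: none
Why: DMAP-catalysed acylation of a primary allylic alcohol by an acid chloride should proceed under mild basic conditions that do not ionize the electron-rich cinnamyl system.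

Step 10
Reactants: 16 (E)-3-Ar-prop-2-en-1-yl 4-phenylbutanoate
Product: 20 3-Ar-2-(2-phenylethyl)pent-4-enoic acid (racemic diastereomer mixture), via lithium enolate 17 (not isolated), via silyl ketene acetal 18 (not isolated), via trimethylsilyl ester 19 (not isolated)
Conditions: LiN(i-Pr)2, THF, −78 °C; Me3SiCl, −78 to 60 °C; then 1 M HCl
Reagents that add atoms: none
Why: Ireland–Claisen rearrangement forms the congested C1–C2 bond of ring B intramolecularly by a [3,3] shift through a chair transition state; the two new stereocentres follow ketene acetal geometry but need no control because both become sp2 later.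

Step 11
Reactants: 20 3-Ar-2-(2-phenylethyl)pent-4-enoic acid
Product: 21 ethyl 3-Ar-2-(2-phenylethyl)pent-4-enoate
Conditions: EtI, K2CO3, DMF, rt
Reagents that add atoms: iodoethane, CCI
Why: SN2 O-alkylation of the carboxylate should give the ethyl ester without touching the hindered α-centre.

Step 12
Reactants: 21 ethyl 3-Ar-2-(2-phenylethyl)pent-4-enoate
Product: 23 ethyl 3-Ar-4-oxo-2-(2-phenylethyl)butanoate, via vicinal diol 22 (not isolated)
Conditions: OsO4 (2 mol %), NaIO4, 2,6-lutidine, dioxane/H2O, rt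
Reagents that add atoms: osmium tetroxide, O=[Os](=O)(=O)=O; sodium periodate, [Na+].[O-]I(=O)(=O)=O
Why: Lemieux–Johnson dihydroxylation and glycol cleavage of the monosubstituted alkene should give the C3 aldehyde and, unlike ozone, spare the electron-rich arenes; the diol stereocentre is transient.

Step 13
Reactants: 24 ethyl propanoate
Product: 26 tert-butyl[(1-ethoxyprop-1-en-1-yl)oxy]dimethylsilane (E/Z mixture), via lithium enolate 25 (not isolated)
Conditions: LiN(i-Pr)2, THF, −78 °C; t-BuMe2SiCl, DMPU, −78 °C to rt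
Reagents that add atoms: tert-butyldimethylsilyl chloride, CC(C)(C)[Si](C)(C)Cl
Why: O-Silylation of the ester lithium enolate is the standard preparation of a distillable ketene silyl acetal.

Step 14
Reactants: 23 ethyl 3-Ar-4-oxo-2-(2-phenylethyl)butanoate; 26 tert-butyl[(1-ethoxyprop-1-en-1-yl)oxy]dimethylsilane
Product: 27 diethyl 4-Ar-3-(tert-butyldimethylsilyloxy)-2-methyl-5-(2-phenylethyl)hexanedioate (diastereomer mixture)
Conditions: HNTf2 (2 mol %), CH2Cl2, −78 °C; NaHCO3 quench
Reagents that add atoms: none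
Why: Mukaiyama aldol addition under silyl triflimide catalysis forms C3–C4 through an open transition state and passes the silyl group to O3 in the same event, so no alkoxide can lactonize onto the C6 ester; the C3 and C4 stereocentres are set without control and the mixture is accepted.

Step 15
Reactants: 27 diethyl 4-Ar-3-(tert-butyldimethylsilyloxy)-2-methyl-5-(2-phenylethyl)hexanedioate
Product: 30 3-methyl-4-(tert-butyldimethylsilyloxy)-5-Ar-6-(2-phenylethyl)-1,2-bis(trimethylsilyloxy)cyclohex-1-ene (diastereomer mixture), via cyclic 1,2-dione 28 (not isolated), via disodium enediolate 29 (not isolated)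
Conditions: Na (4.5 equiv, dispersion), Me3SiCl (6 equiv), toluene, reflux, slow addition
Reagents that add atoms: chlorotrimethylsilane, C[Si](C)(C)Cl
Why: Sodium gives one electron to each ester carbonyl, the two ketyl radical anions couple to form the C5–C6 bond, two ethoxides leave to give dione 28, and two more electrons give enediolate 29, which Me3SiCl silylates on both oxygens. The closest known reaction is the acyloin condensation of hexanedioates under Rühlmann conditions, the standard route to 1,2-bis(trimethylsilyloxy)cyclohexenes. The six-membered carbocycle closes by intramolecular ketyl–ketyl coupling of the chain termini (formally 6-exo-trig attack of one ketyl on the other carbonyl), and the four substituents on C1–C4 favour folded conformers. No stereocentre is created because C5 and C6 end as sp2 carbons, and the four existing centres only have to survive as a mixture. The step needs acyloin coupling to outrun Dieckmann condensation, β-elimination of O3 and lactonization: Me3SiCl removes each ethoxide as EtOSiMe3 and caps the enediolate, O3 is a robust silyl ether and not a ketone, and aryl methyl ethers and arenes are inert to sodium in aprotic toluene.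

Step 16
Reactants: 30 3-methyl-4-(tert-butyldimethylsilyloxy)-5-Ar-6-(2-phenylethyl)-1,2-bis(trimethylsilyloxy)cyclohex-1-ene
Product: 31 2,4-dihydroxy-3-methyl-5-Ar-6-(2-phenylethyl)cyclohexan-1-one (acyloin; mixture of diastereomers and acyloin regioisomers)
Conditions: HF (48% aq.), MeCN, 0 °C to rt
Reagents that add atoms: none
Why: Acidic fluoride desilylation should cleave the two enol silyl ethers and the tert-butyldimethylsilyl ether in one operation without the base that could eliminate O3; the acyloin carbon is protonated unselectively.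

Step 17
Reactants: 31 2,4-dihydroxy-3-methyl-5-Ar-6-(2-phenylethyl)cyclohexan-1-one
Product: 34 2-hydroxy-3-methyl-5-Ar-6-(2-phenylethyl)cyclohexa-2,5-diene-1,4-dione, via cyclohexane-1,2,4-trione 32 (not isolated), via benzene-1,2,4-triol 33 (not isolated)
Conditions: Dess–Martin periodinane (4 equiv), CH2Cl2, rt; NaHCO3 work-up
Reagents that add atoms: none
Why: Dess–Martin oxidation of both secondary alcohols gives the 1,2,4-trione, which is the keto tautomer of a benzene-1,2,4-triol and aromatizes by enolization, and the excess periodinane oxidizes this hydroxyhydroquinone to the 2-hydroxy-1,4-benzoquinone with loss of all ring B stereocentres.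

Step 18
Reactants: 34 2-hydroxy-3-methyl-5-Ar-6-(2-phenylethyl)cyclohexa-2,5-diene-1,4-dione
Product: 35 2-hydroxy-5-{4-methoxy-2-[2-(2-methoxyphenyl)ethyl]-5-methyl-3,6-dioxocyclohexa-1,4-dien-1-yl}-3-methyl-6-(2-phenylethyl)cyclohexa-2,5-diene-1,4-dione
Conditions: (NH4)2Ce(NO3)6 (2.5 equiv), MeCN/H2O, 0 °C
Reagents that add atoms: water, O
Why: Oxidative demethylation of the para-dimethoxy pair of ring A by (NH4)2Ce(NO3)6 should give the 2-methoxy-1,4-benzoquinone and leave the lone anisole ether and the ring B hydroxyquinone intact.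

Step 19
Reactants: 35 2-hydroxy-5-{4-methoxy-2-[2-(2-methoxyphenyl)ethyl]-5-methyl-3,6-dioxocyclohexa-1,4-dien-1-yl}-3-methyl-6-(2-phenylethyl)cyclohexa-2,5-diene-1,4-dione
Product: 36 2-hydroxy-5-{4-hydroxy-2-[2-(2-methoxyphenyl)ethyl]-5-methyl-3,6-dioxocyclohexa-1,4-dien-1-yl}-3-methyl-6-(2-phenylethyl)cyclohexa-2,5-diene-1,4-dione (CNP0202346.0)
Conditions: NaOH (1 M aq.), THF, rt; then 1 M HCl
Reagents that add atoms: sodium hydroxide, [Na+].[OH-]
Why: The methoxyquinone is a vinylogous ester and should be hydrolysed by addition–elimination of hydroxide; both quinone rings are fully substituted, which protects them from base-induced decomposition.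

Compound list
1 | 2-methoxybenzyl chloride | COc1ccccc1CCl | starting material
2 | (2-methoxybenzyl)triphenylphosphonium chloride | COc1ccccc1C[P+](c1ccccc1)(c1ccccc1)c1ccccc1.[Cl-] | intermediate
3 | 3,5-dimethoxy-4-methylbenzaldehyde | COc1cc(C=O)cc(OC)c1C | starting material
4 | (2-methoxybenzylidene)triphenylphosphorane | COc1ccccc1C=P(c1ccccc1)(c1ccccc1)c1ccccc1 | intermediate (not isolated)
5 | 1,3-dimethoxy-5-[2-(2-methoxyphenyl)ethenyl]-2-methylbenzene (E/Z mixture) | COc1ccccc1C=Cc1cc(OC)c(C)c(OC)c1 | intermediate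
6 | 1,3-dimethoxy-5-[2-(2-methoxyphenyl)ethyl]-2-methylbenzene | COc1ccccc1CCc1cc(OC)c(C)c(OC)c1 | intermediate
7 | 2-bromo-1-[2-(2-methoxyphenyl)ethyl]-3,5-dimethoxy-4-methylbenzene | COc1ccccc1CCc1cc(OC)c(C)c(OC)c1Br | intermediate
8 | 1-[2-(2-methoxyphenyl)ethyl]-2,3,5-trimethoxy-4-methylbenzene | COc1ccccc1CCc1cc(OC)c(C)c(OC)c1OC | intermediate
9 | N-(Ar-methylidene)-N-methylmethanaminium chloride | C[N+](C)=Cc1c(CCc2ccccc2OC)c(OC)c(OC)c(C)c1OC.[Cl-] | intermediate (not isolated)
10 | 2-[2-(2-methoxyphenyl)ethyl]-3,4,6-trimethoxy-5-methylbenzaldehyde | O=Cc1c(CCc2ccccc2OC)c(OC)c(OC)c(C)c1OC | intermediate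
11 | triethyl phosphonoacetate | CCOC(=O)CP(=O)(OCC)OCC | starting material
12 | sodium salt of triethyl phosphonoacetate | CCOC(=O)[CH-]P(=O)(OCC)OCC.[Na+] | intermediate (not isolated)
13 | ethyl (E)-3-Ar-prop-2-enoate | CCOC(=O)/C=C/c1c(CCc2ccccc2OC)c(OC)c(OC)c(C)c1OC | intermediate
14 | (E)-3-Ar-prop-2-en-1-ol | OC/C=C/c1c(CCc2ccccc2OC)c(OC)c(OC)c(C)c1OC | intermediate
15 | 4-phenylbutanoyl chloride | O=C(Cl)CCCc1ccccc1 | starting material
16 | (E)-3-Ar-prop-2-en-1-yl 4-phenylbutanoate | O=C(CCCc1ccccc1)OC/C=C/c1c(CCc2ccccc2OC)c(OC)c(OC)c(C)c1OC | intermediate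
17 | lithium enolate of 16 | [Li+].[O-]C(=CCCc1ccccc1)OC/C=C/c1c(CCc2ccccc2OC)c(OC)c(OC)c(C)c1OC | intermediate (not isolated)
18 | trimethylsilyl ketene acetal of 16 | C[Si](C)(C)OC(=CCCc1ccccc1)OC/C=C/c1c(CCc2ccccc2OC)c(OC)c(OC)c(C)c1OC | intermediate (not isolated)
19 | trimethylsilyl 3-Ar-2-(2-phenylethyl)pent-4-enoate | C[Si](C)(C)OC(=O)C(CCc1ccccc1)C(C=C)c1c(CCc2ccccc2OC)c(OC)c(OC)c(C)c1OC | intermediate (not isolated)
20 | 3-Ar-2-(2-phenylethyl)pent-4-enoic acid (diastereomer mixture) | OC(=O)C(CCc1ccccc1)C(C=C)c1c(CCc2ccccc2OC)c(OC)c(OC)c(C)c1OC | intermediate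
21 | ethyl 3-Ar-2-(2-phenylethyl)pent-4-enoate | CCOC(=O)C(CCc1ccccc1)C(C=C)c1c(CCc2ccccc2OC)c(OC)c(OC)c(C)c1OC | intermediate
22 | ethyl 3-Ar-4,5-dihydroxy-2-(2-phenylethyl)pentanoate | CCOC(=O)C(CCc1ccccc1)C(C(O)CO)c1c(CCc2ccccc2OC)c(OC)c(OC)c(C)c1OC | intermediate (not isolated)
23 | ethyl 3-Ar-4-oxo-2-(2-phenylethyl)butanoate | CCOC(=O)C(CCc1ccccc1)C(C=O)c1c(CCc2ccccc2OC)c(OC)c(OC)c(C)c1OC | intermediate
24 | ethyl propanoate | CCC(=O)OCC | starting material
25 | lithium enolate of ethyl propanoate | [Li+].CC=C([O-])OCC | intermediate (not isolated)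
26 | tert-butyl[(1-ethoxyprop-1-en-1-yl)oxy]dimethylsilane (E/Z mixture) | CC=C(OCC)O[Si](C)(C)C(C)(C)C | intermediate
27 | diethyl 4-Ar-3-(tert-butyldimethylsilyloxy)-2-methyl-5-(2-phenylethyl)hexanedioate (diastereomer mixture) | CCOC(=O)C(CCc1ccccc1)C(c1c(CCc2ccccc2OC)c(OC)c(OC)c(C)c1OC)C(O[Si](C)(C)C(C)(C)C)C(C)C(=O)OCC | intermediate
28 | 3-methyl-4-(tert-butyldimethylsilyloxy)-5-Ar-6-(2-phenylethyl)cyclohexane-1,2-dione | O=C1C(=O)C(CCc2ccccc2)C(c2c(CCc3ccccc3OC)c(OC)c(OC)c(C)c2OC)C(O[Si](C)(C)C(C)(C)C)C1C | intermediate (not isolated)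
29 | disodium enediolate of 28 | [Na+].[Na+].[O-]C1=C([O-])C(CCc2ccccc2)C(c2c(CCc3ccccc3OC)c(OC)c(OC)c(C)c2OC)C(O[Si](C)(C)C(C)(C)C)C1C | intermediate (not isolated)
30 | 3-methyl-4-(tert-butyldimethylsilyloxy)-5-Ar-6-(2-phenylethyl)-1,2-bis(trimethylsilyloxy)cyclohex-1-ene (diastereomer mixture) | C[Si](C)(C)OC1=C(O[Si](C)(C)C)C(CCc2ccccc2)C(c2c(CCc3ccccc3OC)c(OC)c(OC)c(C)c2OC)C(O[Si](C)(C)C(C)(C)C)C1C | intermediate
31 | 2,4-dihydroxy-3-methyl-5-Ar-6-(2-phenylethyl)cyclohexan-1-one (mixture) | O=C1C(O)C(C)C(O)C(c2c(CCc3ccccc3OC)c(OC)c(OC)c(C)c2OC)C1CCc1ccccc1 | intermediate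
32 | 3-methyl-5-Ar-6-(2-phenylethyl)cyclohexane-1,2,4-trione | O=C1C(=O)C(C)C(=O)C(c2c(CCc3ccccc3OC)c(OC)c(OC)c(C)c2OC)C1CCc1ccccc1 | intermediate (not isolated)
33 | 3-methyl-5-Ar-6-(2-phenylethyl)benzene-1,2,4-triol | Oc1c(O)c(C)c(O)c(-c2c(CCc3ccccc3OC)c(OC)c(OC)c(C)c2OC)c1CCc1ccccc1 | intermediate (not isolated)
34 | 2-hydroxy-3-methyl-5-Ar-6-(2-phenylethyl)cyclohexa-2,5-diene-1,4-dione | COc1ccccc1CCc1c(C2=C(CCc3ccccc3)C(=O)C(O)=C(C)C2=O)c(OC)c(C)c(OC)c1OC | intermediate
35 | 2-hydroxy-5-{4-methoxy-2-[2-(2-methoxyphenyl)ethyl]-5-methyl-3,6-dioxocyclohexa-1,4-dien-1-yl}-3-methyl-6-(2-phenylethyl)cyclohexa-2,5-diene-1,4-dione | COc1ccccc1CCC1=C(C2=C(CCc3ccccc3)C(=O)C(O)=C(C)C2=O)C(=O)C(C)=C(OC)C1=O | intermediate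
36 | 2-hydroxy-5-{4-hydroxy-2-[2-(2-methoxyphenyl)ethyl]-5-methyl-3,6-dioxocyclohexa-1,4-dien-1-yl}-3-methyl-6-(2-phenylethyl)cyclohexa-2,5-diene-1,4-dione (CNP0202346.0) | COc1ccccc1CCC1=C(C2=C(CCc3ccccc3)C(=O)C(O)=C(C)C2=O)C(=O)C(C)=C(O)C1=O | target

Total step count: 19 (18 in the main line plus step 13 as a side branch).
Longest linear sequence: 18 steps, from 1 to 36 through steps 1–12 and 14–19.

Steps most likely to fail

1. Step 15. The two α-branched ester carbonyls may take up electrons without the ketyls meeting, so that open-chain reduction, Dieckmann condensation or expulsion of the β-silyloxy group overtakes ring closure. The fallback makes the same C5–C6 bond by pinacol coupling at the aldehyde level and sets out from 27. LiAlH4 in THF at 0 °C should give 4-Ar-3-(tert-butyldimethylsilyloxy)-2-methyl-5-(2-phenylethyl)hexane-1,6-diol F1. Swern oxidation (DMSO, (COCl)2, Et3N, −78 °C) should give the corresponding hexanedial F2. SmI2 in THF from −78 °C to rt should close it to 3-methyl-4-(tert-butyldimethylsilyloxy)-5-Ar-6-(2-phenylethyl)cyclohexane-1,2-diol F3. HF in MeCN should then free 3-methyl-5-Ar-6-(2-phenylethyl)cyclohexane-1,2,4-triol F4. Oxidation with DMSO and (CF3CO)2O followed by Et3N should give trione 32, which enolizes to 33 and is oxidized by air to 34, where the route is rejoined.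

2. Step 14. Silyl transfer may stall if the aryl ethers sequester the silyl Lewis acid, or the α-aryl aldehyde may enolize under it; any aldol oxygen left unsilylated would then close onto the C6 ester. The fallback sets out from 23 and uses a preformed nucleophile in place of Lewis-acid group transfer. Lithium enolate 25 (from 24 and LiN(i-Pr)2) is added in THF at −78 °C and quenched cold with AcOH to give diethyl 4-Ar-3-hydroxy-2-methyl-5-(2-phenylethyl)hexanedioate F5. This is silylated at once with t-BuMe2SiOTf and 2,6-lutidine in CH2Cl2 at −78 °C, before the neutral γ-hydroxy ester can lactonize, and the route is rejoined at 27.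

3. Step 17. Three oxidations and an aromatization have to occur in one flask; the periodinane may cleave the α-hydroxy ketone, the β-hydroxy ketone may dehydrate with loss of O3, or the mixture may stall at mixed oxidation levels. The fallback unveils and oxidizes the oxygens in stages and sets out from 30. Brief treatment with 0.1 M HCl in THF/H2O at 0 °C should remove only the two trimethylsilyl groups and give 2-hydroxy-3-methyl-4-(tert-butyldimethylsilyloxy)-5-Ar-6-(2-phenylethyl)cyclohexan-1-one F6. Cu(OAc)2 in aqueous AcOH/MeOH should oxidize this acyloin to dione 28, isolated here. HF in MeCN should then give 4-hydroxy-3-methyl-5-Ar-6-(2-phenylethyl)cyclohexane-1,2-dione F7. A single alcohol oxidation with Dess–Martin periodinane leads through 32 and 33 to 34, where the route is rejoined.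

Further compounds
F1 | step 15 | 4-Ar-3-(tert-butyldimethylsilyloxy)-2-methyl-5-(2-phenylethyl)hexane-1,6-diol | OCC(CCc1ccccc1)C(c1c(CCc2ccccc2OC)c(OC)c(OC)c(C)c1OC)C(O[Si](C)(C)C(C)(C)C)C(C)CO
F2 | step 15 | 4-Ar-3-(tert-butyldimethylsilyloxy)-2-methyl-5-(2-phenylethyl)hexanedial | O=CC(CCc1ccccc1)C(c1c(CCc2ccccc2OC)c(OC)c(OC)c(C)c1OC)C(O[Si](C)(C)C(C)(C)C)C(C)C=O
F3 | step 15 | 3-methyl-4-(tert-butyldimethylsilyloxy)-5-Ar-6-(2-phenylethyl)cyclohexane-1,2-diol | OC1C(O)C(CCc2ccccc2)C(c2c(CCc3ccccc3OC)c(OC)c(OC)c(C)c2OC)C(O[Si](C)(C)C(C)(C)C)C1C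
F4 | step 15 | 3-methyl-5-Ar-6-(2-phenylethyl)cyclohexane-1,2,4-triol | OC1C(O)C(CCc2ccccc2)C(c2c(CCc3ccccc3OC)c(OC)c(OC)c(C)c2OC)C(O)C1C
F5 | step 14 | diethyl 4-Ar-3-hydroxy-2-methyl-5-(2-phenylethyl)hexanedioate | CCOC(=O)C(CCc1ccccc1)C(c1c(CCc2ccccc2OC)c(OC)c(OC)c(C)c1OC)C(O)C(C)C(=O)OCC
F6 | step 17 | 2-hydroxy-3-methyl-4-(tert-butyldimethylsilyloxy)-5-Ar-6-(2-phenylethyl)cyclohexan-1-one | O=C1C(O)C(C)C(O[Si](C)(C)C(C)(C)C)C(c2c(CCc3ccccc3OC)c(OC)c(OC)c(C)c2OC)C1CCc1ccccc1
F7 | step 17 | 4-hydroxy-3-methyl-5-Ar-6-(2-phenylethyl)cyclohexane-1,2-dione | O=C1C(=O)C(C)C(O)C(c2c(CCc3ccccc3OC)c(OC)c(OC)c(C)c2OC)C1CCc1ccccc1
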